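3 numbers are asked of this flask, and I reach them by asking first where target stops and then how fast it gets there.

| flask | starting material | remark | time |
|---|---|---|---|
| Friday's | 0.12 M | run made earlier |  |
| Wednesday's | 0.19 M | run made earlier |  |
| flask | 0.086 M |  | 30 min |

| run | time / min | target / % |
|---|---|---|
| Friday's | 3.00 | 28.4 |
| Friday's | 5.00 | 36.7 |
| Friday's | 8.00 | 43.5 |
| Friday's | 12.0 | 50.4 |
| Friday's | 20.0 | 53.5 |
| Friday's | 40.0 | 55.2 |
| Wednesday's | 2.50 | 22.6 |
| Wednesday's | 8.00 | 45.5 |
| Wednesday's | 12.0 | 52.7 |
| Wednesday's | 20.0 | 56.0 |
| Wednesday's | 30.0 | 54.6 |
| Wednesday's | 40.0 | 53.9 |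

(scatter of a reading: 1 percentage point)

- amount of target in percent of the starting material charged, at 1.5 min, 8.0 min and 30 min

- the numbers in the tables scatter with a standard deviation of 1 percentage point
- a reading or a percentage of target counts all its forms, free or not

In percent of the charge the two earlier runs nearly overlap. From 20.0 min on, Friday's readings average 54.4% and Wednesday's 54.8%. I pool them into a ceiling of 54.6%, the selectivity for target, and I assume it holds at this flask's charge too.

At 8.00 min the runs read 43.5% and 45.5%. The gap left to the ceiling then gives 3.29 min for the half-time of the approach, the time in which the gap between target and ceiling halves. Applied to this flask, that gives 14.8% at 1.5 min, 44.5% at 8.0 min and 54.5% at 30 min.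

The weak link is the first number, 14.8% at 1.5 min, which rests on a gap read at 8.00 min. Friday's 28.4% at 3.00 min and Wednesday's 22.6% at 2.50 min give an early half-time of 3.01 min, shorter than the one read at 8.00 min, and both carry the scatter of the readings. That lifts my first number to 16.0%, and I commit to it with the other two unchanged.

The forecast says 15.5%, 44% and 55%, holding that “the yield ceiling does not depend noticeably on concentration”. Its first value stands below mine and its last above mine.

The flask gives 16.4%, 45.3% and 55.1%.

    intermediate B → intermediate C (k = 0.00830 s⁻¹)
    starting material ⇌ intermediate A (K = 0.610, k = 0.00370 s⁻¹)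
    intermediate A → side product (k = 0.00580 s⁻¹)
    intermediate C ⇌ intermediate D (K = 1.10, k = 0.0110 s⁻¹)
    crystals ⇌ target, rate k5*(cs5 - [target]) while solid is left; crystals form when [target] > cs5 (solubility = 0.0650 M, k = 0.170 s⁻¹)
    starting material → target (k = 0.00230 s⁻¹)
    intermediate A → intermediate B (k = 3.80 × 10⁻⁴ s⁻¹)
    intermediate B → decomposed reagent (k = 0.00300 s⁻¹)

By its step alone, starting material has a half-life of 5.02 min towards target; towards intermediate A the forward step alone has 3.1 min, but the backward turnover up to 30 min is 49% of the forward one, which I count as 6.18 min net, longer. Counted as two competing rates, these times give 55.2% of the starting material for target, and this flask holds 55.1% of target at 30.0 min. The half-time 3.29 min, with the ceiling 54.6%, gives 52.3% at 15.0 min, where this flask holds 52.9%. On Friday's run it gives 50.2% at 12.0 min, where the reading is 50.4%.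

The earlier runs and the new flask were computed for an exercise; scatter was added.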